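**Plan**

- Retrosynthesis, last operations first: the three alkyl ethers ortho to the two ketones (C2–OEt, C2'–OMe, C4'–OMe) and the C4 silyl ether are unmasked at the end. Before that the C1–acyl bond (Fries shift from C6–O) and the C3'–acyl bond (Friedel–Crafts) are cut.
- Ring A is then cut at C2–C3, C3–C4, C5–C6 and C1–C6 into a diazo enone and a siloxyalkyne that already carries ring B and the bridge CH2. The siloxyalkyne is cut at the alkyne C–O bond and the aryl–CH2 bond back to 2,4,6-trimethoxytoluene.
- Enabling feature: on ring A the oxygens at C2, C4 and C6 alternate with carbon substituents at C1, C3 and C5. C6–O can therefore come from a ketene carbonyl, C4–O from the siloxyalkyne and C2–O from the enol ether of the vinylketene, each in a different protection state.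
- Forward: fragment 1 (diazo enone, steps 1–2) and fragment 2 (siloxyalkyne, steps 3–5) are joined in step 6, which builds ring A, the only ring made (ring B is bought as the arene). Steps 7–11 add the two acyl chains and deprotect.
- Stereochemistry: the target has no stereocentre and no stereogenic double bond, so nothing has to be controlled.

Key step: step 6

Remark: ring A is numbered C1 (pentanoyl carbon) to C6 and ring B C1' (bridge carbon) to C6' (methoxy carbon) as in the target; 3-bromo-1-(trimethylsilyl)prop-1-yne, pentanoyl chloride and butanoyl chloride are taken as purchased, and the ethers ortho to a ketone are assumed to be cleaved by AlCl3 in MeCN faster than the unchelated C6' methyl ether.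

**Route**

Step 1
Reactants: 1 ethyl vinyl ether; 2 N-methoxy-N-methylpropanamide
Product: 4 2-ethoxypent-1-en-3-one, via 1-ethoxyvinyllithium 3 (not isolated)
Conditions: t-BuLi, THF, −78 → 0 °C; then 2, −78 → 0 °C; aq NH4Cl
Reagents that add atoms: none
Why: The vinylic hydrogen next to oxygen in 1 is removed by t-BuLi to give the acyl anion equivalent 3, which adds only once to the Weinreb amide because the chelated tetrahedral adduct persists until work-up (Weinreb ketone synthesis), leaving the ethyl side of 4 as the only enolisable position.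

Step 2
Reactants: 4 2-ethoxypent-1-en-3-one
Product: 6 4-diazo-2-ethoxypent-1-en-3-one, via trifluoroacetyl diketone 5 (not isolated)
Conditions: LiN(SiMe3)2, THF, −78 °C; CF3CO2CH2CF3; aq NH4Cl (crude 5 carried on); then 4-AcNHC6H4SO2N3, Et3N, H2O, MeCN, rt
Reagents that add atoms: 4-acetamidobenzenesulfonyl azide, CC(=O)Nc1ccc(cc1)S(=O)(=O)N=[N+]=[N-]
Why: The kinetic lithium enolate of 4 is C-trifluoroacetylated to the activated 1,3-diketone 5, whose single acidic C–H takes up the diazo group from the sulfonyl azide while the trifluoroacetyl group leaves on the sulfonamide nitrogen (detrifluoroacetylative Regitz diazo transfer), a method suited to base-sensitive enones.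

Step 3
Reactants: 7 2,4,6-trimethoxytoluene; 8 3-bromo-1-(trimethylsilyl)prop-1-yne
Product: 11 trimethyl[3-(2,4,6-trimethoxy-3-methylphenyl)prop-1-yn-1-yl]silane, via aryllithium 9 (not isolated), via arylmagnesium bromide 10 (not isolated)
Conditions: n-BuLi, TMEDA, THF, 0 °C → rt; MgBr2·OEt2, 0 °C; CuBr·SMe2 (10 mol %), 8, −20 °C → rt
Reagents that add atoms: none
Why: The ring C–H flanked by two methoxy groups is the most acidic site of 7 (cooperative directed ortho-metalation), and the derived Grignard reagent 10 is alkylated under copper catalysis at the CH2 of the propargylic bromide (SN2 coupling), the silyl cap shielding the alkyne terminus from SN2' attack and deprotonation.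

Step 4
Reactants: 11 trimethyl[3-(2,4,6-trimethoxy-3-methylphenyl)prop-1-yn-1-yl]silane
Product: 12 1,3,5-trimethoxy-2-methyl-4-(prop-2-yn-1-yl)benzene
Conditions: K2CO3, MeOH, 0 °C → rt
Reagents that add atoms: none
Why: Methoxide attacks silicon of the alkynylsilane and releases the terminal alkyne (protodesilylation), and the brief exposure to a weak base together with the electron-rich aryl group should keep the benzylic propargylic CH2 from isomerising to the allene.

Step 5
Reactants: 12 1,3,5-trimethoxy-2-methyl-4-(prop-2-yn-1-yl)benzene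
Product: 15 triisopropyl{[3-(2,4,6-trimethoxy-3-methylphenyl)prop-1-yn-1-yl]oxy}silane, via lithium acetylide 13 (not isolated), via lithium ynolate 14 (not isolated)
Conditions: n-BuLi, THF, −78 °C; t-BuOOLi (from t-BuOOH and LiN(SiMe3)2), −78 → 0 °C; i-Pr3SiOTf, −78 → 0 °C
Reagents that add atoms: tert-butyl hydroperoxide, CC(C)(C)OO; triisopropylsilyl trifluoromethanesulfonate, CC(C)[Si](OS(=O)(=O)C(F)(F)F)(C(C)C)C(C)C
Why: The acetylide 13 attacks the lithiated oxygen of the peroxide and expels tert-butoxide to give ynolate 14 (electrophilic oxygenation of a carbanion by a lithium alkyl peroxide), and the bulky, hard silyl triflate then traps 14 on oxygen (ynolate O-silylation).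

Step 6
Reactants: 6 4-diazo-2-ethoxypent-1-en-3-one; 15 triisopropyl{[3-(2,4,6-trimethoxy-3-methylphenyl)prop-1-yn-1-yl]oxy}silane
Product: 20 5-ethoxy-4-methyl-3-(triisopropylsilyloxy)-2-(2,4,6-trimethoxy-3-methylbenzyl)phenol, via vinylketene 16 (not isolated), via vinylcyclobutenone 17 (not isolated), via dienylketene 18 (not isolated), via cyclohexadienone 19 (not isolated)
Conditions: hν (medium-pressure Hg lamp, Vycor filter), ClCH2CH2Cl, rt; then 80 °C
Reagents that add atoms: none
Why: Irradiation expels N2 from 6 and the 1-ethoxyvinyl group shifts to the carbene carbon (Wolff rearrangement, C2–C3) to give vinylketene 16, whose ketene C=C is then attacked by the electron-rich siloxyalkyne 15 in a [2+2] cycloaddition (C5–C6 and C3–C4) that closes the transient four-membered ring of 17. On warming, 17 opens by four-electron electrocyclic cleavage to dienylketene 18, which closes ring A by thermal disrotatory six-electron electrocyclisation (C1–C6, six-membered) to dienone 19 and tautomerises to phenol 20. The closest known reaction type is the Danheiser benzannulation in its photochemical Wolff variant with triisopropylsiloxyalkynes. No stereocentre survives, since the quaternary carbon of 17 becomes planar on ring opening and the unproductive double-bond isomer of 18 can return to 17 and reopen. The selectivity needed is the regiochemistry of the [2+2] step, secured by the polarisation of 15: its benzyl-bearing carbon (beta to the silyloxy group) is the nucleophilic end and bonds to the ketene carbonyl carbon, so C5 ends up between C6–OH and C4–OSi. The cascade is neutral, so the enol ether, silyl ether and methyl ethers are untouched and the three ring A oxygens emerge as free OH, silyl ether and ethyl ether.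

Step 7
Reactants: 20 5-ethoxy-4-methyl-3-(triisopropylsilyloxy)-2-(2,4,6-trimethoxy-3-methylbenzyl)phenol; 21 pentanoyl chloride
Product: 22 5-ethoxy-4-methyl-3-(triisopropylsilyloxy)-2-(2,4,6-trimethoxy-3-methylbenzyl)phenyl pentanoate
Conditions: Et3N, DMAP (cat.), CH2Cl2, 0 °C → rt
Reagents that add atoms: none
Why: DMAP-catalysed O-acylation of the single free phenol stores the pentanoyl group on C6–O and at the same time damps ring A towards electrophiles for the next step.

Step 8
Reactants: 22 5-ethoxy-4-methyl-3-(triisopropylsilyloxy)-2-(2,4,6-trimethoxy-3-methylbenzyl)phenyl pentanoate; 23 butanoyl chloride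
Product: 24 2-(3-butanoyl-2,4,6-trimethoxy-5-methylbenzyl)-5-ethoxy-4-methyl-3-(triisopropylsilyloxy)phenyl pentanoate
Conditions: SnCl4, CH2Cl2, −40 → 0 °C
Reagents that add atoms: none
Why: Friedel–Crafts acylation should go to C3' of ring B, the only ring C–H flanked by two methoxy groups and para to a third, whereas C1 of ring A sits next to the deactivating ester oxygen; at low temperature SnCl4 should leave the aryl ester and the hindered silyl ether intact.

Step 9
Reactants: 24 2-(3-butanoyl-2,4,6-trimethoxy-5-methylbenzyl)-5-ethoxy-4-methyl-3-(triisopropylsilyloxy)phenyl pentanoate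
Product: 25 1-[3-(3-butanoyl-2,4,6-trimethoxy-5-methylbenzyl)-6-ethoxy-2-hydroxy-5-methyl-4-(triisopropylsilyloxy)phenyl]pentan-1-one
Conditions: TiCl4, CH2Cl2, 0 °C → rt
Reagents that add atoms: none
Why: Lewis-acid Fries rearrangement moves the pentanoyl group from C6–O to C1, which is ortho to the departing oxygen and the only unsubstituted aromatic carbon left in the molecule, so even an intermolecular acylium pathway can give no regioisomer.

Step 10
Reactants: 25 1-[3-(3-butanoyl-2,4,6-trimethoxy-5-methylbenzyl)-6-ethoxy-2-hydroxy-5-methyl-4-(triisopropylsilyloxy)phenyl]pentan-1-one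
Product: 26 1-[3-(3-butanoyl-2,4,6-trimethoxy-5-methylbenzyl)-6-ethoxy-2,4-dihydroxy-5-methylphenyl]pentan-1-one
Conditions: Bu4NF, AcOH, THF, 0 °C → rt
Reagents that add atoms: none
Why: Fluoride cleaves the aryl silyl ether (Si–F bond formation with a phenoxide leaving group), and acetic acid buffers the phenoxides so that the electron-rich bis-ketone is not held under strongly basic conditions.

Step 11
Reactants: 26 1-[3-(3-butanoyl-2,4,6-trimethoxy-5-methylbenzyl)-6-ethoxy-2,4-dihydroxy-5-methylphenyl]pentan-1-one
Product: 27 1-[3-(3-butanoyl-2,4-dihydroxy-6-methoxy-5-methylbenzyl)-2,4,6-trihydroxy-5-methylphenyl]pentan-1-one (CNP0210501.0)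
Conditions: AlCl3 (excess), MeCN, 0 → 50 °C; then 1 M HCl
Reagents that add atoms: none
Why: AlCl3 moderated by acetonitrile dealkylates aryl ethers only where the ether oxygen and an ortho carbonyl oxygen can bind aluminium together (chelation-controlled ether cleavage, known also for the second alkoxy group of 2-hydroxy-6-alkoxyaryl ketones), which holds for C2–OEt, C2'–OMe and C4'–OMe but not for C6'–OMe, which is para to the butanoyl group and has no chelation partner.

**Compound list**

1 | ethyl vinyl ether | C=COCC | starting material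
2 | N-methoxy-N-methylpropanamide | CCC(=O)N(C)OC | starting material
3 | 1-ethoxyvinyllithium | [Li]C(=C)OCC | intermediate
4 | 2-ethoxypent-1-en-3-one | CCOC(=C)C(=O)CC | intermediate
5 | 5-ethoxy-1,1,1-trifluoro-3-methylhex-5-ene-2,4-dione (racemic, enolisable) | CCOC(=C)C(=O)C(C)C(=O)C(F)(F)F | intermediate
6 | 4-diazo-2-ethoxypent-1-en-3-one | CCOC(=C)C(=O)C(C)=[N+]=[N-] | intermediate
7 | 2,4,6-trimethoxytoluene | Cc1c(OC)cc(OC)cc1OC | starting material
8 | 3-bromo-1-(trimethylsilyl)prop-1-yne | C[Si](C)(C)C#CCBr | starting material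
9 | (2,4,6-trimethoxy-3-methylphenyl)lithium | [Li]c1c(OC)cc(OC)c(C)c1OC | intermediate
10 | (2,4,6-trimethoxy-3-methylphenyl)magnesium bromide | Br[Mg]c1c(OC)cc(OC)c(C)c1OC | intermediate
11 | trimethyl[3-(2,4,6-trimethoxy-3-methylphenyl)prop-1-yn-1-yl]silane | C[Si](C)(C)C#CCc1c(OC)cc(OC)c(C)c1OC | intermediate
12 | 1,3,5-trimethoxy-2-methyl-4-(prop-2-yn-1-yl)benzene | C#CCc1c(OC)cc(OC)c(C)c1OC | intermediate
13 | [3-(2,4,6-trimethoxy-3-methylphenyl)prop-1-yn-1-yl]lithium | [Li]C#CCc1c(OC)cc(OC)c(C)c1OC | intermediate
14 | lithium 3-(2,4,6-trimethoxy-3-methylphenyl)prop-1-yn-1-olate | [Li]OC#CCc1c(OC)cc(OC)c(C)c1OC | intermediate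
15 | triisopropyl{[3-(2,4,6-trimethoxy-3-methylphenyl)prop-1-yn-1-yl]oxy}silane | CC(C)[Si](OC#CCc1c(OC)cc(OC)c(C)c1OC)(C(C)C)C(C)C | intermediate
16 | 3-ethoxy-2-methylbuta-1,3-dien-1-one | CCOC(=C)C(C)=C=O | intermediate
17 | 4-(1-ethoxyvinyl)-4-methyl-3-(triisopropylsilyloxy)-2-(2,4,6-trimethoxy-3-methylbenzyl)cyclobut-2-en-1-one (racemic, transient) | O=C1C(Cc2c(OC)cc(OC)c(C)c2OC)=C(O[Si](C(C)C)(C(C)C)C(C)C)C1(C)C(=C)OCC | intermediate
18 | (3E)-5-ethoxy-4-methyl-3-(triisopropylsilyloxy)-2-(2,4,6-trimethoxy-3-methylbenzyl)hexa-1,3,5-trien-1-one | O=C=C(Cc1c(OC)cc(OC)c(C)c1OC)/C(O[Si](C(C)C)(C(C)C)C(C)C)=C(/C)C(=C)OCC | intermediate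
19 | 5-ethoxy-4-methyl-3-(triisopropylsilyloxy)-2-(2,4,6-trimethoxy-3-methylbenzyl)cyclohexa-2,4-dien-1-one | O=C1CC(OCC)=C(C)C(O[Si](C(C)C)(C(C)C)C(C)C)=C1Cc1c(OC)cc(OC)c(C)c1OC | intermediate
20 | 5-ethoxy-4-methyl-3-(triisopropylsilyloxy)-2-(2,4,6-trimethoxy-3-methylbenzyl)phenol | CCOc1cc(O)c(Cc2c(OC)cc(OC)c(C)c2OC)c(O[Si](C(C)C)(C(C)C)C(C)C)c1C | intermediate
21 | pentanoyl chloride | CCCCC(Cl)=O | starting material
22 | 5-ethoxy-4-methyl-3-(triisopropylsilyloxy)-2-(2,4,6-trimethoxy-3-methylbenzyl)phenyl pentanoate | CCCCC(=O)Oc1cc(OCC)c(C)c(O[Si](C(C)C)(C(C)C)C(C)C)c1Cc1c(OC)cc(OC)c(C)c1OC | intermediate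
23 | butanoyl chloride | CCCC(Cl)=O | starting material
24 | 2-(3-butanoyl-2,4,6-trimethoxy-5-methylbenzyl)-5-ethoxy-4-methyl-3-(triisopropylsilyloxy)phenyl pentanoate | CCCCC(=O)Oc1cc(OCC)c(C)c(O[Si](C(C)C)(C(C)C)C(C)C)c1Cc1c(OC)c(C(=O)CCC)c(OC)c(C)c1OC | intermediate
25 | 1-[3-(3-butanoyl-2,4,6-trimethoxy-5-methylbenzyl)-6-ethoxy-2-hydroxy-5-methyl-4-(triisopropylsilyloxy)phenyl]pentan-1-one | CCCCC(=O)c1c(OCC)c(C)c(O[Si](C(C)C)(C(C)C)C(C)C)c(Cc2c(OC)c(C(=O)CCC)c(OC)c(C)c2OC)c1O | intermediate
26 | 1-[3-(3-butanoyl-2,4,6-trimethoxy-5-methylbenzyl)-6-ethoxy-2,4-dihydroxy-5-methylphenyl]pentan-1-one | CCCCC(=O)c1c(OCC)c(C)c(O)c(Cc2c(OC)c(C(=O)CCC)c(OC)c(C)c2OC)c1O | intermediate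
27 | 1-[3-(3-butanoyl-2,4-dihydroxy-6-methoxy-5-methylbenzyl)-2,4,6-trihydroxy-5-methylphenyl]pentan-1-one | CCCCC(=O)c1c(O)c(C)c(O)c(Cc2c(O)c(C(=O)CCC)c(O)c(C)c2OC)c1O | target

**Summary and risks**

Total step count: 11. Longest linear sequence: 9 steps (7 to 27 through steps 3–11); the diazo enone branch adds 2 steps.

Steps most likely to fail:

1. Step 11. On each ketone the first-freed phenol ties up the carbonyl as an aluminium chelate, so the second ortho ether may cleave slowly. Forcing the reaction may then erode the hindered C6' methyl ether or the methylene bridge. The fallback relays the chelation through acetates so that every cleavage is a first chelation event. It sets out from 26 and returns at 27.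
   - BCl3 in CH2Cl2 at −78 → 0 °C should remove one ring B ortho methyl group and give 1-[3-(3-butanoyl-2-hydroxy-4,6-dimethoxy-5-methylbenzyl)-6-ethoxy-2,4-dihydroxy-5-methylphenyl]pentan-1-one F1 (the 4'-hydroxy regioisomer, if formed, converges on 27 by the same sequence).
   - Ac2O, pyridine and DMAP cap the three phenols as 2-(2-acetoxy-3-butanoyl-4,6-dimethoxy-5-methylbenzyl)-5-ethoxy-4-methyl-6-pentanoyl-1,3-phenylene diacetate F2.
   - With no free ortho phenol left to hold boron, a second BCl3 treatment at −78 → 0 °C is directed by each ketone to its remaining ortho ether (C2 ethyl, C4' methyl) and gives 2-(2-acetoxy-3-butanoyl-4-hydroxy-6-methoxy-5-methylbenzyl)-5-hydroxy-4-methyl-6-pentanoyl-1,3-phenylene diacetate F3.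
   - K2CO3 in degassed MeOH removes the acetates to give 27.

2. Step 6. The methyl-bearing carbene may undergo 1,2-hydrogen shift to a divinyl ketone in competition with the Wolff shift, and the disubstituted ketene may be captured slowly and lost to photodegradation or to acylation of the product phenol. The fallback reaches the same vinylketene 16 without a carbene. 3-Ethoxy-2-methylcyclobut-2-en-1-one F4, made by [2+2] cycloaddition of ketene (from acetyl chloride and Et3N) with 1-ethoxyprop-1-yne, is heated with 15 in toluene at 110 °C. Four-electron ring opening of F4 gives 16, which enters the same cycloaddition and electrocyclisation cascade. The fallback sets out from 15 and returns at 20.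

3. Step 5. Oxygen transfer from the peroxide to the acetylide may be incomplete, base may isomerise the propargyl arene to the allene, and the ynolate may be silylated on carbon. The fallback makes ynolate 14 by Kowalski ester homologation. It sets out from 7 and returns at 15.
   - Friedel–Crafts acylation of 7 with ethyl chlorooxoacetate (TiCl4, CH2Cl2, −20 °C) gives ethyl 2-oxo-2-(2,4,6-trimethoxy-3-methylphenyl)acetate F5.
   - Ionic hydrogenation (Et3SiH, CF3CO2H) reduces the aryl ketone to ethyl 2-(2,4,6-trimethoxy-3-methylphenyl)acetate F6.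
   - Treatment of F6 with LiCHBr2 (from CH2Br2 and lithium 2,2,6,6-tetramethylpiperidide, THF, −78 °C), then LiN(SiMe3)2 and n-BuLi with warming, rearranges the bromo enolate to 14, which is trapped with i-Pr3SiCl to give 15.

Further compounds
F1 | step 11 | 1-[3-(3-butanoyl-2-hydroxy-4,6-dimethoxy-5-methylbenzyl)-6-ethoxy-2,4-dihydroxy-5-methylphenyl]pentan-1-one | CCCCC(=O)c1c(OCC)c(C)c(O)c(Cc2c(O)c(C(=O)CCC)c(OC)c(C)c2OC)c1O
F2 | step 11 | 2-(2-acetoxy-3-butanoyl-4,6-dimethoxy-5-methylbenzyl)-5-ethoxy-4-methyl-6-pentanoyl-1,3-phenylene diacetate | CCCCC(=O)c1c(OCC)c(C)c(OC(C)=O)c(Cc2c(OC(C)=O)c(C(=O)CCC)c(OC)c(C)c2OC)c1OC(C)=O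
F3 | step 11 | 2-(2-acetoxy-3-butanoyl-4-hydroxy-6-methoxy-5-methylbenzyl)-5-hydroxy-4-methyl-6-pentanoyl-1,3-phenylene diacetate | CCCCC(=O)c1c(O)c(C)c(OC(C)=O)c(Cc2c(OC(C)=O)c(C(=O)CCC)c(O)c(C)c2OC)c1OC(C)=O
F4 | step 6 | 3-ethoxy-2-methylcyclobut-2-en-1-one | CCOC1=C(C)C(=O)C1
F5 | step 5 | ethyl 2-oxo-2-(2,4,6-trimethoxy-3-methylphenyl)acetate | CCOC(=O)C(=O)c1c(OC)cc(OC)c(C)c1OC
F6 | step 5 | ethyl 2-(2,4,6-trimethoxy-3-methylphenyl)acetate | CCOC(=O)Cc1c(OC)cc(OC)c(C)c1OC
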